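## Retrosynthetic overview

1. Target 30 ⇐ furanone ester 28 (acidolysis of the C2 tert-butyl ester, decarboxylation, desilylation) ⇐ bridged 4-methylene-dihydrofuran 26 (ozonolysis of C1=CH2). C1 is carried as a methylidene and C2 as an ester, and both are removed at the end.
2. 26 ⇐ open-chain 25 by one palladium-catalysed C,O-annulation of a β-keto ester with a tertiary propargylic carbonate in the same chain. It forms C2–C1 and O–C10, closes the ten-membered carbocycle and the oxygen-bridged five-membered ring together, and sets quaternary C10.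
3. Enabling feature: in the 3(2H)-furanone ring O–C3=C2–C1(=O)–C10, the O/C2 pair is the oxygen and carbon of a β-keto ester enolate, and the C1/C10 pair is the central and carbinol carbon of a methyl-bearing propargylic carbonate. The two pairs sit at the two ends of the C3→C10 chain, so their union is also the macrocyclization.
4. 25 ⇐ bromide 14 + aldehyde 19: indium-mediated allylation (C7–C8, regenerates the α-methylene γ-lactone, 6,7-trans), Mitsunobu angeloylation (inverts C8), acetal hydrolysis, Roskamp homologation (brings C2).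
5. 14 ⇐ N-pent-4-enoyl oxazolidinone (auxiliary-controlled orthoformate alkylation, C4), catalytic asymmetric 2-(ethoxycarbonyl)allylation (C6, γ-lactone), allylic bromination; 19 ⇐ 4,4-dimethoxybutan-2-one + ethynylmagnesium bromide. Ring order: γ-lactone (step 6), then ten-membered carbocycle and dihydrofuran together (step 14).

Key step: step 14

Remark (numbering): locants C1–C15 are germacrane locants: C1 ketone carbon, C2 ring =CH, C3 enol-ether carbon, C4 CH(CH2OH), C5 CH2, C6 lactone CH–O, C7, C8 CH–O-angelate, C9 CH2, C10 C(CH3)–O, C11=C13 methylidene, C12 lactone C=O, C14 methyl, C15 CH2OH.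

Remark (assumption): the carbonate-bearing carbon (future C10) is introduced racemic and carried as an epimer mixture in 20, 22, 23 and 25. It is drawn without configuration because step 14 ionizes it.

## Route

Step 1
Reactants: 1 (4S)-4-benzyl-1,3-oxazolidin-2-one; 2 pent-4-enoyl chloride
Product: 3 (4S)-4-benzyl-3-(pent-4-enoyl)-1,3-oxazolidin-2-one
Conditions: Et3N, DMAP (cat.), CH2Cl2, 0 °C → rt
Reagents that add atoms: none
Why: DMAP-catalysed N-acylation of the oxazolidinone installs the auxiliary that will control C4; no stereocentre is formed.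

Step 2
Reactants: 3 (4S)-4-benzyl-3-(pent-4-enoyl)-1,3-oxazolidin-2-one; 4 trimethyl orthoformate
Product: 6 (4S)-4-benzyl-3-[(2R)-2-(dimethoxymethyl)pent-4-enoyl]-1,3-oxazolidin-2-one, via titanium enolate 5 (not isolated)
Conditions: TiCl4, i-Pr2NEt, CH2Cl2, 0 °C; then HC(OMe)3, 0 °C
Reagents that add atoms: none
Why: Auxiliary-controlled alkylation of the chelated (Z)-titanium enolate by the dimethoxycarbenium ion from the orthoformate should occur on the face opposite the benzyl group, setting C4 (2R in 6, the later 4S) and bringing C3 as a masked aldehyde.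

Step 3
Reactants: 6 (4S)-4-benzyl-3-[(2R)-2-(dimethoxymethyl)pent-4-enoyl]-1,3-oxazolidin-2-one
Product: 7 (2S)-2-(dimethoxymethyl)pent-4-en-1-ol
Conditions: LiBH4, MeOH (1 equiv), Et2O, 0 °C
Reagents that add atoms: none
Why: Reductive cleavage of the N-acyloxazolidinone by borohydride gives the primary alcohol (the later C15–OH) without touching C4 and returns the auxiliary.

Step 4
Reactants: 7 (2S)-2-(dimethoxymethyl)pent-4-en-1-ol
Product: 8 tert-butyl{[(2S)-2-(dimethoxymethyl)pent-4-en-1-yl]oxy}dimethylsilane
Conditions: TBSCl, imidazole, CH2Cl2, rt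
Reagents that add atoms: tert-butyldimethylsilyl chloride, CC(C)(C)[Si](C)(C)Cl
Why: Standard silylation of the primary alcohol gives a TBS ether that is to be removed only in the final acidic step.

Step 5
Reactants: 8 tert-butyl{[(2S)-2-(dimethoxymethyl)pent-4-en-1-yl]oxy}dimethylsilane
Product: 10 (3S)-3-({[tert-butyl(dimethyl)silyl]oxy}methyl)-4,4-dimethoxybutanal, via ozonide 9 (not isolated)
Conditions: O3, CH2Cl2, −78 °C; then Me2S, −78 °C → rt
Reagents that add atoms: ozone, [O-][O+]=O
Why: Ozonolysis with reductive work-up cleaves the terminal alkene to the C6 aldehyde, while the acetal and silyl ether are inert.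

Step 6
Reactants: 10 (3S)-3-({[tert-butyl(dimethyl)silyl]oxy}methyl)-4,4-dimethoxybutanal; 11 ethyl 2-(bromomethyl)prop-2-enoate
Product: 13 (5R)-5-[(2S)-3-{[tert-butyl(dimethyl)silyl]oxy}-2-(dimethoxymethyl)propyl]-3-methylideneoxolan-2-one, via silylated hydroxy ester 12 (not isolated)
Conditions: CrCl2 (10 mol %), chiral 1,8-bis(4-isopropyloxazolin-2-yl)-3,6-di-tert-butylcarbazole ligand (12 mol %, antipode directing Si-face attack), i-Pr2NEt (cat.), Mn, TMSCl, THF, rt; then PPTS (cat.), MeOH, rt
Reagents that add atoms: none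
Why: Catalytic asymmetric Nozaki–Hiyama–Kishi-type 2-(alkoxycarbonyl)allylation should add the ligand-bound allylchromium to the Si face of the aldehyde (reagent control, sets 6R), and the γ-hydroxy ester lactonizes once desilylated in methanol, which also keeps the dimethyl acetal intact.

Step 7
Reactants: 13 (5R)-5-[(2S)-3-{[tert-butyl(dimethyl)silyl]oxy}-2-(dimethoxymethyl)propyl]-3-methylideneoxolan-2-one
Product: 14 (5R)-3-(bromomethyl)-5-[(2S)-3-{[tert-butyl(dimethyl)silyl]oxy}-2-(dimethoxymethyl)propyl]furan-2(5H)-one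
Conditions: NBS (1.05 equiv), AIBN (cat.), K2CO3 (solid), PhCF3, 80 °C
Reagents that add atoms: N-bromosuccinimide, O=C1CCC(=O)N1Br
Why: Wohl–Ziegler allylic bromination should abstract hydrogen at the only allylic CH2 (C7) and brominate the allyl radical at its exocyclic terminus, giving the conjugated 3-(bromomethyl)butenolide and leaving C6 untouched.

Step 8
Reactants: 15 4,4-dimethoxybutan-2-one; 16 ethynylmagnesium bromide
Product: 18 5,5-dimethoxy-3-methylpent-1-yn-3-yl methyl carbonate (racemic), via magnesium alkoxide 17 (not isolated)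
Conditions: THF, 0 °C; then ClCO2Me, 0 °C → rt
Reagents that add atoms: methyl chloroformate, COC(=O)Cl
Why: 1,2-Addition of the alkynyl Grignard reagent to the methyl ketone and acylation of the tertiary alkoxide in the same flask give the propargylic carbonate; the racemic carbinol centre is harmless because step 14 ionizes it.

Step 9
Reactants: 18 5,5-dimethoxy-3-methylpent-1-yn-3-yl methyl carbonate
Product: 19 methyl 3-methyl-5-oxopent-1-yn-3-yl carbonate (racemic)
Conditions: AcOH/H2O (4:1), rt; used crude
Reagents that add atoms: water, O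
Why: Mild acid hydrolysis of the dimethyl acetal frees the C8 aldehyde while the tertiary carbonate survives; the aldehyde is used at once to avoid β-elimination.

Step 10
Reactants: 14 (5R)-3-(bromomethyl)-5-[(2S)-3-{[tert-butyl(dimethyl)silyl]oxy}-2-(dimethoxymethyl)propyl]furan-2(5H)-one; 19 methyl 3-methyl-5-oxopent-1-yn-3-yl carbonate
Product: 20 (4R,5R)-5-[(2S)-3-{[tert-butyl(dimethyl)silyl]oxy}-2-(dimethoxymethyl)propyl]-4-{(1S)-1-hydroxy-3-[(methoxycarbonyl)oxy]-3-methylpent-4-yn-1-yl}-3-methylideneoxolan-2-one
Conditions: In powder, THF/H2O (4:1), rt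
Reagents that add atoms: none
Why: Indium-mediated Barbier allylation should react at the γ-carbon (C7) of the allylindium through a closed chair transition state on the face anti to the C6 side chain, regenerating the α-methylene lactone and giving the 6,7-trans adduct with the E-crotyl-type anti relation at C7/C8 (8S), so C7 is correct and C8 is epimeric to the target.

Step 11
Reactants: 20 allylation product (8S alcohol); 21 angelic acid, (2Z)-2-methylbut-2-enoic acid
Product: 22 (1R)-1-[(2R,3S)-2-[(2S)-3-{[tert-butyl(dimethyl)silyl]oxy}-2-(dimethoxymethyl)propyl]-4-methylidene-5-oxooxolan-3-yl]-3-[(methoxycarbonyl)oxy]-3-methylpent-4-yn-1-yl (2Z)-2-methylbut-2-enoate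
Conditions: PPh3, DIAD, toluene, 0 °C → rt
Reagents that add atoms: none
Why: Mitsunobu esterification displaces the activated C8 oxygen by angelate in an SN2 step, inverting C8 to the required 8R, and avoids angelate-to-tiglate isomerization because the acid is never activated as an acyl electrophile.

Step 12
Reactants: 22 angelate dimethyl acetal
Product: 23 (1R)-1-[(2R,3S)-2-[(2S)-3-{[tert-butyl(dimethyl)silyl]oxy}-2-formylpropyl]-4-methylidene-5-oxooxolan-3-yl]-3-[(methoxycarbonyl)oxy]-3-methylpent-4-yn-1-yl (2Z)-2-methylbut-2-enoate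
Conditions: In(OTf)3 (2 mol %), acetone/H2O (20:1), rt; used crude
Reagents that add atoms: water, O
Why: Lewis-acid-catalysed acetal hydrolysis under nearly neutral conditions frees the C3 aldehyde while the TBS ether, the esters and the carbonate are kept.

Step 13
Reactants: 23 C3 aldehyde; 24 tert-butyl diazoacetate
Product: 25 tert-butyl (4S)-4-({[tert-butyl(dimethyl)silyl]oxy}methyl)-5-[(2R,3S)-3-{(1R)-3-[(methoxycarbonyl)oxy]-3-methyl-1-[(2Z)-2-methylbut-2-enoyloxy]pent-4-yn-1-yl}-4-methylidene-5-oxooxolan-2-yl]-3-oxopentanoate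
Conditions: SnCl2 (10 mol %), CH2Cl2, rt
Reagents that add atoms: none
Why: Roskamp homologation (addition of the diazo ester to the aldehyde, 1,2-hydride shift, loss of N2) gives the β-keto ester without base, so C4 and the two Michael acceptors are preserved.

Step 14
Reactants: 25 β-keto ester propargylic carbonate
Product: 26 tert-butyl (4S,6R,7S,8R,10S)-8-angeloyloxy-15-[tert-butyl(dimethyl)silyl]oxy-1-methylidene-3,10-epoxygermacra-2,11(13)-dien-12,6-olide-2-carboxylate
Conditions: Pd2(dba)3·CHCl3 (10 mol %), dppe (25 mol %), THF, 65 °C, syringe-pump addition of 25 (final 1 mM)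
Reagents that add atoms: none
Why: Proposed new method: zerovalent palladium ionizes the tertiary propargylic carbonate (CO2 lost, methoxide released as the only base) to an allenyl/η3-propargyl palladium cation; the β-keto ester carbon C2 adds to its central carbon C1, proton transfer to the terminal carbon gives a π-allyl palladium complex, and the C3 enol oxygen then attacks its tertiary terminus C10, so that C2–C1 and O–C10 form in one catalytic cycle. The closest known reaction is the palladium-catalysed annulation of propargylic carbonates with β-keto esters to 4-methylene-4,5-dihydrofurans, which is established between two molecules and is used here, without precedent, within one chain to close a medium ring. The ten-membered carbocycle closes by C-alkylation at the sp carbon with the terminal CH left outside the ring (10-exo-dig), and the oxygen-bridged five-membered ring closes by 5-exo-trig allylic etherification that leaves C1=CH2 exocyclic. The only new stereocentre, quaternary C10, is set by the substrate: its precursor centre is erased on ionization, the enol oxygen can reach the allyl terminus only across the ring, and the approach that keeps the C8 ester and the trans-fused lactone on the outer side of the forming oxa-bridged bicycle (10S) is expected to be preferred, with re-ionization of the allylic C–O bond allowing the epimers to equilibrate toward it. The step needs C- before O-alkylation (secured by the soft, doubly stabilized carbon nucleophile), oxygen attack at the tertiary rather than the CH2 allyl terminus (secured by its greater cationic character, as at the substituted terminus in the bimolecular reaction) and ring closure rather than oligomerization (secured by slow addition at high dilution and by the lactone, which holds the C5 and C8 arms on adjacent ring carbons). The α-methylene lactone, the angelate and C4 are expected to survive because no external base is added.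

Step 15
Reactants: 26 bridged 4-methylene-dihydrofuran
Product: 28 tert-butyl (4S,6R,7S,8R,10S)-8-angeloyloxy-15-[tert-butyl(dimethyl)silyl]oxy-1-oxo-3,10-epoxygermacra-2,11(13)-dien-12,6-olide-2-carboxylate, via secondary ozonide 27 (not isolated)
Conditions: O3 (1.0 equiv, Sudan red 7B indicator), CH2Cl2, −78 °C; then Me2S
Reagents that add atoms: ozone, [O-][O+]=O
Why: Ozonolysis should take the electron-rich exocyclic 1,1-disubstituted alkene of the dienol ether ahead of the ester-deactivated, tetrasubstituted C2=C3 bond and the two acrylate-type alkenes, turning C1=CH2 into the C1 ketone of the 3(2H)-furanone.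

Step 16
Reactants: 28 furanone tert-butyl ester
Product: 30 (4S,6R,7S,8R,10S)-8-angeloyloxy-15-hydroxy-1-oxo-3,10-epoxygermacra-2,11(13)-dien-12,6-olide (CNP0108636.1), via carboxylic acid 29 (not isolated)
Conditions: TFA/CH2Cl2/H2O (10:10:1), rt; concentrate; MeCN/H2O, 45 °C; aq. NaHCO3 work-up
Reagents that add atoms: none
Why: Acidolysis cleaves the tert-butyl ester and the TBS ether, and the β-keto acid then decarboxylates (through reversible hydration and opening of the vinylogous ester at C3 and re-closure by the C10 oxygen), leaving C2–H without affecting any stereocentre.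

## Compound list

1 | (4S)-4-benzyl-1,3-oxazolidin-2-one | O=C1N[C@@H](Cc2ccccc2)CO1 | starting material
2 | pent-4-enoyl chloride | C=CCCC(=O)Cl | starting material
3 | (4S)-4-benzyl-3-(pent-4-enoyl)-1,3-oxazolidin-2-one | C=CCCC(=O)N1[C@@H](Cc2ccccc2)COC1=O | intermediate
4 | trimethyl orthoformate | COC(OC)OC | starting material
5 | trichlorotitanium (Z)-enolate of 3 (not isolated) | C=CC/C=C(\O[Ti](Cl)(Cl)Cl)N1[C@@H](Cc2ccccc2)COC1=O | intermediate
6 | (4S)-4-benzyl-3-[(2R)-2-(dimethoxymethyl)pent-4-enoyl]-1,3-oxazolidin-2-one | C=CC[C@@H](C(=O)N1[C@@H](Cc2ccccc2)COC1=O)C(OC)OC | intermediate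
7 | (2S)-2-(dimethoxymethyl)pent-4-en-1-ol | C=CC[C@@H](CO)C(OC)OC | intermediate
8 | tert-butyl{[(2S)-2-(dimethoxymethyl)pent-4-en-1-yl]oxy}dimethylsilane | C=CC[C@@H](CO[Si](C)(C)C(C)(C)C)C(OC)OC | intermediate
9 | 3-[(2S)-3-{[tert-butyl(dimethyl)silyl]oxy}-2-(dimethoxymethyl)propyl]-1,2,4-trioxolane (ozonide, not isolated) | C1(C[C@@H](CO[Si](C)(C)C(C)(C)C)C(OC)OC)OCOO1 | intermediate
10 | (3S)-3-({[tert-butyl(dimethyl)silyl]oxy}methyl)-4,4-dimethoxybutanal | O=CC[C@@H](CO[Si](C)(C)C(C)(C)C)C(OC)OC | intermediate
11 | ethyl 2-(bromomethyl)prop-2-enoate | C=C(CBr)C(=O)OCC | starting material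
12 | ethyl (4R,6S)-7-{[tert-butyl(dimethyl)silyl]oxy}-6-(dimethoxymethyl)-2-methylidene-4-[(trimethylsilyl)oxy]heptanoate (not isolated) | C=C(C[C@@H](C[C@@H](CO[Si](C)(C)C(C)(C)C)C(OC)OC)O[Si](C)(C)C)C(=O)OCC | intermediate
13 | (5R)-5-[(2S)-3-{[tert-butyl(dimethyl)silyl]oxy}-2-(dimethoxymethyl)propyl]-3-methylideneoxolan-2-one | C=C1C[C@@H](C[C@@H](CO[Si](C)(C)C(C)(C)C)C(OC)OC)OC1=O | intermediate
14 | (5R)-3-(bromomethyl)-5-[(2S)-3-{[tert-butyl(dimethyl)silyl]oxy}-2-(dimethoxymethyl)propyl]furan-2(5H)-one | BrCC1=C[C@@H](C[C@@H](CO[Si](C)(C)C(C)(C)C)C(OC)OC)OC1=O | intermediate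
15 | 4,4-dimethoxybutan-2-one | CC(=O)CC(OC)OC | starting material
16 | ethynylmagnesium bromide | C#C[Mg]Br | starting material
17 | bromomagnesium 5,5-dimethoxy-3-methylpent-1-yn-3-olate (racemic, not isolated) | COC(CC(C)(O[Mg]Br)C#C)OC | intermediate
18 | 5,5-dimethoxy-3-methylpent-1-yn-3-yl methyl carbonate (racemic) | COC(CC(C)(OC(=O)OC)C#C)OC | intermediate
19 | methyl 3-methyl-5-oxopent-1-yn-3-yl carbonate (racemic) | O=CCC(C)(OC(=O)OC)C#C | intermediate
20 | (4R,5R)-5-[(2S)-3-{[tert-butyl(dimethyl)silyl]oxy}-2-(dimethoxymethyl)propyl]-4-{(1S)-1-hydroxy-3-[(methoxycarbonyl)oxy]-3-methylpent-4-yn-1-yl}-3-methylideneoxolan-2-one (both epimers at the carbonate carbon) | C=C1C(=O)O[C@H](C[C@@H](CO[Si](C)(C)C(C)(C)C)C(OC)OC)[C@H]1[C@@H](O)CC(C)(OC(=O)OC)C#C | intermediate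
21 | angelic acid, (2Z)-2-methylbut-2-enoic acid | C/C=C(/C)C(=O)O | starting material
22 | (1R)-1-[(2R,3S)-2-[(2S)-3-{[tert-butyl(dimethyl)silyl]oxy}-2-(dimethoxymethyl)propyl]-4-methylidene-5-oxooxolan-3-yl]-3-[(methoxycarbonyl)oxy]-3-methylpent-4-yn-1-yl (2Z)-2-methylbut-2-enoate (both epimers at the carbonate carbon) | C=C1C(=O)O[C@H](C[C@@H](CO[Si](C)(C)C(C)(C)C)C(OC)OC)[C@H]1[C@H](OC(=O)/C(C)=C\C)CC(C)(OC(=O)OC)C#C | intermediate
23 | (1R)-1-[(2R,3S)-2-[(2S)-3-{[tert-butyl(dimethyl)silyl]oxy}-2-formylpropyl]-4-methylidene-5-oxooxolan-3-yl]-3-[(methoxycarbonyl)oxy]-3-methylpent-4-yn-1-yl (2Z)-2-methylbut-2-enoate (both epimers at the carbonate carbon) | C=C1C(=O)O[C@H](C[C@@H](CO[Si](C)(C)C(C)(C)C)C=O)[C@H]1[C@H](OC(=O)/C(C)=C\C)CC(C)(OC(=O)OC)C#C | intermediate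
24 | tert-butyl diazoacetate | CC(C)(C)OC(=O)C=[N+]=[N-] | starting material
25 | tert-butyl (4S)-4-({[tert-butyl(dimethyl)silyl]oxy}methyl)-5-[(2R,3S)-3-{(1R)-3-[(methoxycarbonyl)oxy]-3-methyl-1-[(2Z)-2-methylbut-2-enoyloxy]pent-4-yn-1-yl}-4-methylidene-5-oxooxolan-2-yl]-3-oxopentanoate (both epimers at the carbonate carbon) | C=C1C(=O)O[C@H](C[C@@H](CO[Si](C)(C)C(C)(C)C)C(=O)CC(=O)OC(C)(C)C)[C@H]1[C@H](OC(=O)/C(C)=C\C)CC(C)(OC(=O)OC)C#C | intermediate
26 | tert-butyl (4S,6R,7S,8R,10S)-8-angeloyloxy-15-[tert-butyl(dimethyl)silyl]oxy-1-methylidene-3,10-epoxygermacra-2,11(13)-dien-12,6-olide-2-carboxylate | C=C1C(=O)O[C@@H]2C[C@@H](CO[Si](C)(C)C(C)(C)C)C3=C(C(=O)OC(C)(C)C)C(=C)[C@](C)(C[C@@H](OC(=O)/C(C)=C\C)[C@@H]12)O3 | intermediate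
27 | secondary ozonide of 26 (spiro-1,2,4-trioxolane at C1, not isolated) | C=C1C(=O)O[C@@H]2C[C@@H](CO[Si](C)(C)C(C)(C)C)C3=C(C(=O)OC(C)(C)C)C4(OCOO4)[C@](C)(C[C@@H](OC(=O)/C(C)=C\C)[C@@H]12)O3 | intermediate
28 | tert-butyl (4S,6R,7S,8R,10S)-8-angeloyloxy-15-[tert-butyl(dimethyl)silyl]oxy-1-oxo-3,10-epoxygermacra-2,11(13)-dien-12,6-olide-2-carboxylate | C=C1C(=O)O[C@@H]2C[C@@H](CO[Si](C)(C)C(C)(C)C)C3=C(C(=O)OC(C)(C)C)C(=O)[C@](C)(C[C@@H](OC(=O)/C(C)=C\C)[C@@H]12)O3 | intermediate
29 | (4S,6R,7S,8R,10S)-8-angeloyloxy-15-hydroxy-1-oxo-3,10-epoxygermacra-2,11(13)-dien-12,6-olide-2-carboxylic acid (not isolated) | C=C1C(=O)O[C@@H]2C[C@@H](CO)C3=C(C(=O)O)C(=O)[C@](C)(C[C@@H](OC(=O)/C(C)=C\C)[C@@H]12)O3 | intermediate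
30 | (4S,6R,7S,8R,10S)-8-angeloyloxy-15-hydroxy-1-oxo-3,10-epoxygermacra-2,11(13)-dien-12,6-olide (CNP0108636.1) | C=C1C(=O)O[C@@H]2C[C@@H](CO)C3=CC(=O)[C@](C)(C[C@@H](OC(=O)/C(C)=C\C)[C@@H]12)O3 | target

## Step count and risk

Total step count: 16.
Longest linear sequence: 14 steps (steps 1–7 and 10–16); steps 8–9 form the second branch.

Steps most likely to fail:

1. Step 14 (proposed new method). The ring closure may lose to oligomerization or to β-hydride elimination of the allenylpalladium intermediate, or it may close with poor facial selectivity at C10. Fallback, by known reactions that make the two bonds one after the other: starting from 25, an In(NTf2)3-catalysed Conia-ene cycloisomerization (toluene, 80 °C, high dilution), which is established for ω-alkynyl β-keto esters up to large rings, would join C2 to the internal alkyne carbon and give the ten-membered tertiary allylic carbonate F1. Pd(PPh3)4 in THF would then ionize the now allylic carbonate, and intramolecular Tsuji–Trost O-allylation by the enol oxygen at C10 would return to the route at 26. If only the C10 selectivity is at fault, the same step would be run with a chiral bisphosphine ligand.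

2. Step 11. Elimination across C8–C9 or C7–C8, or participation of the neighbouring carbonate carbonyl, may take the place of clean SN2 inversion at the hindered C8 carbinol. Fallback: starting from 20, chloromethanesulfonyl chloride and pyridine (CH2Cl2, 0 °C) would give the chloromethanesulfonate F2. Displacement with cesium angelate (from 21 and Cs2CO3; 18-crown-6, toluene, 50 °C) would proceed with inversion and return to the route at 22.

3. Step 15. Over-oxidation may occur, with ozone also cleaving the C2=C3 enol-ether bond or attacking the α-methylene lactone and angelate alkenes. Fallback: starting from 26, osmium-catalysed dihydroxylation (OsO4 cat., NMO, acetone/H2O, 0 °C) would take the least hindered, most electron-rich alkene and give the 1,2-diol F3. Glycol cleavage with NaIO4 (THF/H2O) would return to the route at 28.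

## Further compounds

F1 | step 14 | tert-butyl (4S,6R,7S,8R)-8-angeloyloxy-15-[tert-butyl(dimethyl)silyl]oxy-10-[(methoxycarbonyl)oxy]-1-methylidene-3-oxogermacr-11(13)-en-12,6-olide-2-carboxylate (epimers at C2 and C10) | C=C1C(=O)O[C@@H]2C[C@@H](CO[Si](C)(C)C(C)(C)C)C(=O)C(C(=O)OC(C)(C)C)C(=C)C(C)(OC(=O)OC)C[C@@H](OC(=O)/C(C)=C\C)[C@@H]12
F2 | step 11 | (1S)-1-[(2R,3S)-2-[(2S)-3-{[tert-butyl(dimethyl)silyl]oxy}-2-(dimethoxymethyl)propyl]-4-methylidene-5-oxooxolan-3-yl]-3-[(methoxycarbonyl)oxy]-3-methylpent-4-yn-1-yl chloromethanesulfonate | C=C1C(=O)O[C@H](C[C@@H](CO[Si](C)(C)C(C)(C)C)C(OC)OC)[C@H]1[C@@H](OS(=O)(=O)CCl)CC(C)(OC(=O)OC)C#C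
F3 | step 15 | tert-butyl (4S,6R,7S,8R,10S)-8-angeloyloxy-15-[tert-butyl(dimethyl)silyl]oxy-1-hydroxy-1-(hydroxymethyl)-3,10-epoxygermacra-2,11(13)-dien-12,6-olide-2-carboxylate (either C1 epimer) | C=C1C(=O)O[C@@H]2C[C@@H](CO[Si](C)(C)C(C)(C)C)C3=C(C(=O)OC(C)(C)C)C(O)(CO)[C@](C)(C[C@@H](OC(=O)/C(C)=C\C)[C@@H]12)O3
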